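(All constants are invented; the result is computed.)

Count this flask not in seconds but in exposure, the running integral of [free monomer] over time, and ask what chain length a given exposure allows.

free monomer 0.77 M; protic impurity 0.385 M; initiator 2 mol%; time 15 s

- whether the average number of monomer units in a chain (chains begun, living or dead) reaches 30 by 15 s (no / yes)
- average number of monomer units in a chain (chains begun, living or dead) at 15 s

- the average divides the monomer in chains by the number of chains begun, living and dead together
- run time (flask): 15 s

    free monomer + living end → monomer in chains + living end, rate k1*[living end]*[free monomer] (k1 = 3.2 L mol⁻¹ s⁻¹)
    free monomer + initiator → living end + monomer in chains (k2 = 0.10 L mol⁻¹ s⁻¹)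
    protic impurity + free monomer → quenched substrate (k3 = 0.29 L mol⁻¹ s⁻¹)
    initiator + monomer in chains → spent initiator (k4 = 1.4 L mol⁻¹ s⁻¹)

Initiation, growth and quenching each run in proportion to [free monomer], so I divided that factor out and, setting aside the step to spent initiator, had pseudo-first-order decays on the new clock: the protic impurity left is its charge times e to the minus 0.29 L mol⁻¹ s⁻¹ times exposure, and the initiator falls the same way with 0.10 L mol⁻¹ s⁻¹. Calling x the product of 0.10 L mol⁻¹ s⁻¹ and exposure, integrating growth over the chains begun gave a length of one plus 32.0 times the quantity x over (one minus e to the minus x), less one; at a given exposure the monomer charge and the initiator charge both drop out of this length.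

I then took two extreme versions of the flask. If [free monomer] stayed at its charge, exposure was 11.6 M·s and the length 23.0. If the impurity took its whole charge from the monomer at once, exposure was 5.78 M·s and the length 11.1. I expected the real flask between them, since its [free monomer] starts at the value of the first version and the impurity's half-life at charge is 3.1 s, shorter than the run, so I added to the second version the impurity charge divided by the product of 0.29 L mol⁻¹ s⁻¹ and the monomer charge, which is the extra exposure while an impurity decays at its rate at charge, and I set aside the monomer that growth takes. That gave an exposure, the time integral of [free monomer] up to the asked time, of 7.50 M·s, and a length of 14.5, so my answer on reaching 30 was no.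

The forecast said no, with a length of 14, below mine, the ratio “still climbing only slowly”.

The simulation gave no and a length of 14.3 at 15 s.

In this flask half of the quenching up to the asked time was done by 2.97 s and half of the chain growth by 8.64 s, and the 12% of protic impurity left at 15.0 s reads as an exposure of 7.19 M·s, beside the 7.50 M·s I carried. The neighbour charged with 0.65 M of protic impurity kept 21% of it, which reads as an exposure of 5.43 M·s and, by the same rule, a length of 10.5, and that flask gave 10.3.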